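Route in one sentence: ring C is closed and C2 is set by dehydrogenative O1–C2 bond formation through a ring B para-quinone methide. This methide is raised by C–H oxidation of an enantiopure, amino-acid-derived α-hydroxydihydrochalcone whose only stereocentre is C3.

## Structural features

The target is a flavanonol. A phloroglucinol-type ring A is fused through C4a and C8a to a dihydropyranone ring C (O1, C2, C3, C4), and a 4-hydroxyphenyl ring B sits on C2. Ring A is fully differentiated: a chelated OH at C5, H at C6, OMe at C7 and a prenyl chain at C8 next to O1. The two stereocentres, C2 (R, aryl) and C3 (R, OH), are adjacent and trans, with both substituents equatorial. Both are labile. C3 is alpha to the C4 ketone, and the O1–C2 bond can open either from a C3 enolate or, pushed by the 4'-OH of ring B, through a para-quinone methide; base also diverts such compounds to benzofuranones, and air with base gives flavonols. The prenyl alkene is sensitive to strong acid, electrophilic oxidants and quinone oxidants. The real difficulty is twofold: fixing the labile C2/C3 pair in the absolute sense, and placing the prenyl chain at C8 rather than C6 while only O5 stays free. The key step exploits two features. C2 is the benzylic carbon para to the 4'-OH of ring B, so it is the methide carbon of a latent quinone methide. Without the prenyl group the two ortho-hydroxyls of ring A are equivalent, so O1–C2 can be closed from a CH2 precursor with C3 as its only stereocentre.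

## Logic of the disconnections

**19 to 18.** The two O–acyl bonds at O3 and O4' are cut. These esters are needed earlier. A free O4' would open O1–C2 through the quinone methide channel during the heated rearrangement, and O3 and O4' would compete with O5 in the etherification. The skeleton is not simplified. The forward step must cleave two esters without base (lability of C2/C3, benzofuranone rearrangement, aerial oxidation) and without acid strong enough to attack the prenyl alkene.

**18 to 15.** The C8–C1'' bond is cut and the chain is re-attached by the same carbon C1'' to O5. Direct electrophilic prenylation cannot tell C6 from C8. O5, however, is a unique oxygen, C6 is its only open ortho position and C8 is its para position. Two consecutive [3,3] shifts carry the chain from O5 to C6 to C8, invert the allyl unit twice (so the normal prenyl chain results) and return the free 5-OH. A regiochemical problem at carbon becomes a chemoselective O-alkylation. The demand is that the second shift (16 to 17) outruns enolisation of 16.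

**15 to 13 and 14.** The O5–C1'' bond is cut. This gives a five-carbon alcohol and a flavanonol with a single acidic O–H. The forward step must alkylate a chelated, weakly nucleophilic phenol without base-induced opening of ring C.

**13 to 12.** The same two O–acyl bonds are cut, on the unprenylated core. The forward step must leave the chelated 5-OH untouched.

**12 to 10 (key disconnection).** The O1–C2 bond is cut and C2 is returned to the CH2 oxidation level. Ring C and the stereocentre C2 disappear. Ring A becomes locally symmetric with two equivalent ortho-hydroxyls, and one stereocentre (C3) remains in an open chain. The forward step must oxidise one benzylic C–H para to a free phenol, trap the resulting 11 with a ring A oxygen faster than 11 can tautomerise, and let C3 dictate C2. The closure also desymmetrises ring A, which creates the single chelated 5-OH used by the later prenyl relay.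

**10 to 9, then to 5 and 7.** Four acetal O–C bonds are cut first, then the C4–C4a bond. The molecule splits into a symmetric ring A nucleophile and a C6–C3 acyl donor that already holds C3. The forward step needs metalation of 7 between its two acetal-bearing oxygens, and acyl transfer that never exposes an enolisable ketone to a strong base.

**5 to 4, 3 and 1; 7 to 6.** Acetal O–C bonds, the amide C–N bond and finally the C3–O bond (exchanged for C–N) are cut. All carbons of ring B, C2, C3 and C4, and the configuration at C3, come from 1. The forward step must replace N by O with net retention. Compound 7 goes back to 6 by cutting two acetal O–C bonds.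

## Other disconnections considered

**Alternative 1:** (first to come to mind) Cut O1–C2 and the C2–C3 bond at the alkene level.

- *Forward route.* Aldol condensation of the prenylated acetophenone A1 with the ring B aldehyde component gives chalcone A2. A catalytic asymmetric nucleophilic epoxidation of A2 gives A3, followed by deprotection and opening of the epoxide by a ring A oxygen.
- *Regiochemistry.* With the prenyl group present the two ortho oxygens of ring A differ. They would need separate protecting groups to prevent closure to the 6-prenyl series. C-prenylation on the way to A1 is itself not regioselective.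
- *Stereocontrol.* The 2',6'-dioxygenated enone of A2 is twisted and electron-rich, so it is a weak acceptor for hydroperoxide, yet both stereocentres would rest on that one reagent-controlled step.
- *Relay to C2.* A3 carries a para-oxygenated aryl group on the epoxide. It should open with cationic character, so the configuration at the benzylic carbon is not relayed cleanly.
- *Preference.* The chosen plan takes C3 from the chiral pool, derives C2 from it, and postpones the regiochemical question until a unique oxygen is available to answer it.

**Alternative 2:** Cut C3–C4, a union of two carbonyl carbons.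

- *Forward route.* An intramolecular crossed benzoin reaction of the racemic dialdehyde A4, catalysed by a chiral triazolylidene carbene. The easily racemised alpha-aryl-alpha-aryloxy aldehyde centre would make the closure a dynamic kinetic resolution that sets C2 and C3 together.
- *Objections from mechanism.* The ring A aldehyde that must become the acyl anion equivalent is di-ortho-substituted and strongly electron-rich. The carbene should therefore add to the aliphatic aldehyde instead. From there the coupling polarity would be reversed, or the aryloxide at C2 would be expelled by internal redox.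
- *Preference.* The idea is attractive on paper, but the substrate works against it at every selectivity-determining point.

**Alternative 3:** Cut C2–C1'.

- *Forward route.* Enantioselective conjugate addition of boronic acid A6 to the achiral 3-oxygenated chromone A5, with Pd(OCOCF3)2 and a pyridine-oxazoline ligand (divalent palladium). Protonation at C3 then gives the trans isomer.
- *Objections.* The oxygen on C3 pushes electron density onto C2, and the alpha-substituent slows carbopalladation, so A5 is a much poorer acceptor than a plain chromone. The prenyl alkene offers the aryl-palladium species a second site. Making A5 requires oxidation at C3 of a chromone in the presence of the prenyl group, or again a late prenylation, so the step count rises.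
- *Preference.* The chosen plan reaches the same two stereocentres from an open-chain precursor that is four steps from an amino acid.

Key step: step 7

Assumption: the SMILES descriptors translate to (2R,3R), the trans series. Flavonoid numbering (O1, C2 to C8a, C1' to C6', prenyl C1'' to C5'') is used throughout.

## Steps

**Step 1**
Reactants: 1 D-tyrosine
Product: 3 (R)-2-hydroxy-3-(4-hydroxyphenyl)propanoic acid, via alpha-lactone 2 (not isolated)
Conditions: NaNO2, 1 M aq H2SO4, 0 °C to rt
Reagents that add atoms: water, O
Why: Diazotisation and hydrolysis of an alpha-amino acid proceeds with net retention, because the carboxylate displaces N2 with inversion to give 2 and water opens 2 at the same carbon with a second inversion. The (R) centre of 1 thus becomes C3 of the target, and low temperature limits nitrosation of the phenol ring.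

**Step 2**
Reactants: 3 (R)-2-hydroxy-3-(4-hydroxyphenyl)propanoic acid
Product: 4 (R)-2-hydroxy-3-(4-hydroxyphenyl)-N-methoxy-N-methylpropanamide
Conditions: MeNH(OMe)·HCl, EDC·HCl, HOBt, iPr2NEt, CH2Cl2/DMF, 0 °C to rt
Reagents that add atoms: N,O-dimethylhydroxylamine hydrochloride, CNOC.Cl
Why: Carbodiimide amide coupling through the HOBt active ester; the amine outcompetes the free hydroxyl groups, and the active ester keeps the alpha centre intact.

**Step 3**
Reactants: 4 (R)-2-hydroxy-3-(4-hydroxyphenyl)-N-methoxy-N-methylpropanamide
Product: 5 (R)-N-methoxy-2-(methoxymethoxy)-3-[4-(methoxymethoxy)phenyl]-N-methylpropanamide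
Conditions: MOMCl (3 equiv), iPr2NEt, CH2Cl2, 0 °C to rt
Reagents that add atoms: chloromethyl methyl ether, COCCl
Why: O-alkylation to acetal ethers masks both acidic O–H groups in one operation before the organolithium step; no bond to the stereocentre is touched.

**Step 4**
Reactants: 6 5-methoxyresorcinol
Product: 7 1-methoxy-3,5-bis(methoxymethoxy)benzene
Conditions: MOMCl (2.5 equiv), iPr2NEt, CH2Cl2, 0 °C to rt
Reagents that add atoms: chloromethyl methyl ether, COCCl
Why: Standard acetal protection of phenols; the two OMOM groups also serve as the directing groups of step 5.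

**Step 5**
Reactants: 7 1-methoxy-3,5-bis(methoxymethoxy)benzene; 5 (R)-N-methoxy-2-(methoxymethoxy)-3-[4-(methoxymethoxy)phenyl]-N-methylpropanamide
Product: 9 (R)-1-[4-methoxy-2,6-bis(methoxymethoxy)phenyl]-2-(methoxymethoxy)-3-[4-(methoxymethoxy)phenyl]propan-1-one, via aryllithium 8 (not isolated)
Conditions: 7, n-BuLi, THF, 0 °C; then 5, −78 °C to 0 °C; aq NH4Cl
Reagents that add atoms: none
Why: Directed ortho-metalation should occur at the carbon flanked by both chelating OMOM groups (cooperative effect, stronger than OMe), followed by Weinreb ketone synthesis. The chelated tetrahedral adduct survives until the quench, so neither over-addition nor enolisation of a free ketone by 8 can erode the alpha centre.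

**Step 6**
Reactants: 9 (R)-1-[4-methoxy-2,6-bis(methoxymethoxy)phenyl]-2-(methoxymethoxy)-3-[4-(methoxymethoxy)phenyl]propan-1-one
Product: 10 (R)-1-(2,6-dihydroxy-4-methoxyphenyl)-2-hydroxy-3-(4-hydroxyphenyl)propan-1-one
Conditions: 3 M aq HCl, MeOH, 45 °C
Reagents that add atoms: none
Why: Acid-catalysed acetal exchange with methanol removes all four MOM groups; no acid-labile group is present yet, and the doubly chelated aryl ketone enolises only slowly, so the alpha centre should hold.

**Step 7**
Reactants: 10 (R)-1-(2,6-dihydroxy-4-methoxyphenyl)-2-hydroxy-3-(4-hydroxyphenyl)propan-1-one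
Product: 12 (2R,3R)-3,5-dihydroxy-2-(4-hydroxyphenyl)-7-methoxychroman-4-one, via para-quinone methide 11 (not isolated)
Conditions: DDQ (1.0 equiv), 1,4-dioxane, rt, argon, dark
Reagents that add atoms: none
Why: Proposed new method: DDQ should abstract hydride from the benzylic CH2 para to the free OH of ring B, with loss of the phenolic proton, to give 11; this is the only site in 10 that can deliver a stabilised cation, since ring A has no benzylic hydrogen and is deactivated by its chelated acyl group. One of the two equivalent ortho-hydroxyls of ring A then adds to the methide carbon in a 1,6-oxa-conjugate addition that rearomatises ring B and closes ring C (O1–C2) in the 6-exo-trig mode, so no regiochemical question arises. The closest known reaction type is the DDQ-mediated oxidative cyclisation of 1-(2-hydroxyphenyl)-3-(4-oxyphenyl)propanes to flavans; the extension is its use on an alpha-hydroxydihydrochalcone, where the benzylic carbon stands next to a carbinol and a ketone. C2 is controlled by C3: allylic 1,3-strain places the C3–H bond in the plane of the methide, with the acyl tether over one face and the OH under the other, and attack from the tether face sets H2 and H3 anti, which is the trans (2R,3R) isomer with both substituents equatorial. The same conformer holds C3–H orthogonal to the pi system, which should slow the tautomerisation of 11 to an achiral enol that would erase C3. Any cis isomer can reopen to 11 through the free 4'-OH and close again, so kinetic and thermodynamic control point to the same product. One equivalent of oxidant at room temperature is chosen because dehydrogenation of flavanone-type rings needs forcing conditions, and the prenyl group is deliberately absent because DDQ converts ortho-prenylphenols into chromenes.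

**Step 8**
Reactants: 12 (2R,3R)-3,5-dihydroxy-2-(4-hydroxyphenyl)-7-methoxychroman-4-one
Product: 13 (2R,3R)-2-(4-acetoxyphenyl)-5-hydroxy-7-methoxy-4-oxochroman-3-yl acetate
Conditions: Ac2O (2.2 equiv), pyridine, 0 °C
Reagents that add atoms: acetic anhydride, CC(=O)OC(C)=O
Why: Partial acetylation of a dihydroflavonol; the 5-OH is locked in a hydrogen bond to the C4 carbonyl and is the least nucleophilic hydroxyl, so O4' and O3 should react first. Capping O4' also closes the quinone methide channel and so freezes C2.

**Step 9**
Reactants: 13 (2R,3R)-2-(4-acetoxyphenyl)-5-hydroxy-7-methoxy-4-oxochroman-3-yl acetate; 14 3-methylbut-2-en-1-ol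
Product: 15 (2R,3R)-2-(4-acetoxyphenyl)-7-methoxy-5-(3-methylbut-2-enyloxy)-4-oxochroman-3-yl acetate
Conditions: PPh3, DIAD, THF, 0 °C to rt
Reagents that add atoms: none
Why: Mitsunobu etherification, known for the chelated 5-OH of acetylated flavanones; 13 offers a single acidic O–H, and activated 14 is displaced at its primary carbon. The near-neutral medium avoids the base-induced opening of ring C, and no stereocentre is touched.

**Step 10**
Reactants: 15 (2R,3R)-2-(4-acetoxyphenyl)-7-methoxy-5-(3-methylbut-2-enyloxy)-4-oxochroman-3-yl acetate
Product: 18 (2R,3R)-2-(4-acetoxyphenyl)-5-hydroxy-7-methoxy-8-(3-methylbut-2-enyl)-4-oxochroman-3-yl acetate, via ortho-dienone 16 (not isolated), via para-dienone 17 (not isolated)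
Conditions: Eu(fod)3 (europium tris(6,6,7,7,8,8,8-heptafluoro-2,2-dimethyloctane-3,5-dionate), 10 mol %), PhCl, 85 °C
Reagents that add atoms: none
Why: Lewis-acid-catalysed aromatic Claisen rearrangement followed by Cope rearrangement (para-Claisen sequence), known for 5-O-prenyl flavanones and flavonols: trivalent europium bound at the C4 carbonyl and O5 speeds the [3,3] shift to C6, the only open ortho position, giving 16. The crowded 1,1-dimethylallyl group then moves by a second [3,3] shift to C8 (17), and enolisation restores ring A and the chelated 5-OH. The double allyl inversion returns the normal prenyl chain, and C2 and C3 take no part.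

**Step 11**
Reactants: 18 (2R,3R)-2-(4-acetoxyphenyl)-5-hydroxy-7-methoxy-8-(3-methylbut-2-enyl)-4-oxochroman-3-yl acetate
Product: 19 (2R,3R)-3,5-dihydroxy-2-(4-hydroxyphenyl)-7-methoxy-8-(3-methylbut-2-enyl)chroman-4-one
Conditions: HCl (cat., from a methanolic stock solution), MeOH, rt
Reagents that add atoms: none
Why: Acid-catalysed transesterification removes both acetates without the base that would open ring C or enolise C3. Prenylated flavonoids tolerate dilute methanolic HCl, and here the prenyl group has no neighbouring free OH (O1 and 7-OMe flank it), so chroman formation is impossible.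

## Compound list

1 | D-tyrosine, (R)-2-amino-3-(4-hydroxyphenyl)propanoic acid | N[C@H](Cc1ccc(O)cc1)C(=O)O | starting material
2 | (S)-3-(4-hydroxybenzyl)oxiran-2-one (alpha-lactone) | O1[C@@H](Cc2ccc(O)cc2)C1=O | intermediate
3 | (R)-2-hydroxy-3-(4-hydroxyphenyl)propanoic acid | O[C@H](Cc1ccc(O)cc1)C(=O)O | intermediate
4 | (R)-2-hydroxy-3-(4-hydroxyphenyl)-N-methoxy-N-methylpropanamide | O[C@H](Cc1ccc(O)cc1)C(=O)N(C)OC | intermediate
5 | (R)-N-methoxy-2-(methoxymethoxy)-3-[4-(methoxymethoxy)phenyl]-N-methylpropanamide | COCO[C@H](Cc1ccc(OCOC)cc1)C(=O)N(C)OC | intermediate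
6 | 5-methoxyresorcinol (5-methoxybenzene-1,3-diol) | COc1cc(O)cc(O)c1 | starting material
7 | 1-methoxy-3,5-bis(methoxymethoxy)benzene | COCOc1cc(OC)cc(OCOC)c1 | intermediate
8 | [4-methoxy-2,6-bis(methoxymethoxy)phenyl]lithium | [Li]c1c(OCOC)cc(OC)cc1OCOC | intermediate
9 | (R)-1-[4-methoxy-2,6-bis(methoxymethoxy)phenyl]-2-(methoxymethoxy)-3-[4-(methoxymethoxy)phenyl]propan-1-one | COCO[C@H](Cc1ccc(OCOC)cc1)C(=O)c1c(OCOC)cc(OC)cc1OCOC | intermediate
10 | (R)-1-(2,6-dihydroxy-4-methoxyphenyl)-2-hydroxy-3-(4-hydroxyphenyl)propan-1-one | O[C@H](Cc1ccc(O)cc1)C(=O)c1c(O)cc(OC)cc1O | intermediate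
11 | 4-[(2R)-3-(2,6-dihydroxy-4-methoxyphenyl)-2-hydroxy-3-oxopropylidene]cyclohexa-2,5-dien-1-one | O[C@H](C=C1C=CC(=O)C=C1)C(=O)c1c(O)cc(OC)cc1O | intermediate
12 | (2R,3R)-3,5-dihydroxy-2-(4-hydroxyphenyl)-7-methoxychroman-4-one | COc1cc(O)c2c(c1)O[C@H](c1ccc(O)cc1)[C@@H](O)C2=O | intermediate
13 | (2R,3R)-2-(4-acetoxyphenyl)-5-hydroxy-7-methoxy-4-oxochroman-3-yl acetate | COc1cc(O)c2c(c1)O[C@H](c1ccc(OC(C)=O)cc1)[C@@H](OC(C)=O)C2=O | intermediate
14 | 3-methylbut-2-en-1-ol | CC(C)=CCO | starting material
15 | (2R,3R)-2-(4-acetoxyphenyl)-7-methoxy-5-(3-methylbut-2-enyloxy)-4-oxochroman-3-yl acetate | COc1cc(OCC=C(C)C)c2c(c1)O[C@H](c1ccc(OC(C)=O)cc1)[C@@H](OC(C)=O)C2=O | intermediate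
16 | (2R,3R)-2-(4-acetoxyphenyl)-7-methoxy-6-(2-methylbut-3-en-2-yl)-4,5-dioxo-3,4,5,6-tetrahydro-2H-chromen-3-yl acetate (C6 epimers) | COC=1C(C(C)(C)C=C)C(=O)C2=C(C=1)O[C@H](c1ccc(OC(C)=O)cc1)[C@@H](OC(C)=O)C2=O | intermediate
17 | (2R,3R)-2-(4-acetoxyphenyl)-7-methoxy-8-(3-methylbut-2-enyl)-4,5-dioxo-3,4,5,8-tetrahydro-2H-chromen-3-yl acetate (C8 epimers) | COC1=CC(=O)C2=C(C1CC=C(C)C)O[C@H](c1ccc(OC(C)=O)cc1)[C@@H](OC(C)=O)C2=O | intermediate
18 | (2R,3R)-2-(4-acetoxyphenyl)-5-hydroxy-7-methoxy-8-(3-methylbut-2-enyl)-4-oxochroman-3-yl acetate | COc1cc(O)c2c(c1CC=C(C)C)O[C@H](c1ccc(OC(C)=O)cc1)[C@@H](OC(C)=O)C2=O | intermediate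
19 | (2R,3R)-3,5-dihydroxy-2-(4-hydroxyphenyl)-7-methoxy-8-(3-methylbut-2-enyl)chroman-4-one | COc1cc(O)c2c(c1CC=C(C)C)O[C@H](c1ccc(O)cc1)[C@@H](O)C2=O | target

## Step count and least certain steps

Total: 11 steps. The longest linear sequence is 10 steps (1 to 19 through steps 1 to 3 and 5 to 11). Step 4 is the single step of the short branch.

**Step 7 (key step, proposed new method).**

- *What may go wrong.* Hydride abstraction may be slowed by the electron-withdrawing carbinol and ketone next to the benzylic carbon. The methide may tautomerise by loss of the C3 proton, which erases the only stereocentre and opens the way to benzofuranone-type closure. The unhindered ring B phenol may couple with the oxidant at oxygen. The closed product may be dehydrogenated further.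
- *Fallback (known chemistry).* It sets out from 7 and comes back at 12.
  - 7 is lithiated to 8 and acylated with N-methoxy-N-methylacetamide to give 1-[4-methoxy-2,6-bis(methoxymethoxy)phenyl]ethanone F1.
  - Claisen–Schmidt condensation (KOH, EtOH) with 4-(methoxymethoxy)benzaldehyde F2 gives (E)-1-[4-methoxy-2,6-bis(methoxymethoxy)phenyl]-3-[4-(methoxymethoxy)phenyl]prop-2-en-1-one F3.
  - Juliá–Colonna epoxidation (poly-L-leucine, urea·H2O2, DBU, THF) gives the trans (alphaR,betaS)-epoxide [4-methoxy-2,6-bis(methoxymethoxy)phenyl]{(2R,3S)-3-[4-(methoxymethoxy)phenyl]oxiran-2-yl}methanone F4.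
  - HCl in MeOH then removes the three MOM groups and closes ring C at the benzylic carbon with inversion, giving 12.

**Step 5.**

- *What may go wrong.* Acyl transfer to a di-ortho-substituted aryllithium is slow. Deprotonation of the alpha C–H of 5 may then compete and erode the configuration, or the amide may be returned unchanged.
- *Fallback.* It sets out from 5 and 8 and comes back at 9. Compound 5 is reduced with iBu2AlH (THF, −78 °C) to (R)-2-(methoxymethoxy)-3-[4-(methoxymethoxy)phenyl]propanal F5. Aryllithium 8 adds to this far more electrophilic carbonyl at −78 °C to give (2R)-1-[4-methoxy-2,6-bis(methoxymethoxy)phenyl]-2-(methoxymethoxy)-3-[4-(methoxymethoxy)phenyl]propan-1-ol F6 as a mixture of carbinol epimers. Oxidation with DMP (CH2Cl2, NaHCO3) merges both epimers into 9.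

**Step 6.**

- *What may go wrong.* The secondary alkyl MOM ether may need acid and heat strong enough to enolise the alpha-hydroxy ketone. That would cause partial loss of configuration at the future C3 or a ketol shift.
- *Fallback.* It sets out from 3 and comes back at 10, and it avoids an alkyl MOM ether altogether.
  - 3 is condensed with 2,2-dimethoxypropane (cat. TsOH, acetone) to (R)-5-(4-hydroxybenzyl)-2,2-dimethyl-1,3-dioxolan-4-one F7.
  - The phenol is protected (MOMCl, iPr2NEt) to give (R)-5-[4-(methoxymethoxy)benzyl]-2,2-dimethyl-1,3-dioxolan-4-one F8.
  - Aryllithium 8 adds to the lactone carbonyl at −78 °C. The quench releases acetone and gives (R)-2-hydroxy-1-[4-methoxy-2,6-bis(methoxymethoxy)phenyl]-3-[4-(methoxymethoxy)phenyl]propan-1-one F9.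
  - The three aryl MOM ethers of F9 fall with catalytic HCl in MeOH at rt to give 10.

**Step 10.**

- *What may go wrong.* The sequence may stop at the ortho stage, through enolisation of 16 before the Cope shift. The Lewis acid may also ionise the prenyl ether, with loss of the chain or unselective recombination.
- *Fallback.* It sets out from 12 and comes back at 19. It replaces the sigmatropic relay by direct Friedel–Crafts C-prenylation of unprotected 12 with 2-methylbut-3-en-2-ol and BF3·OEt2 in dioxane at rt, followed by chromatographic separation of the positional isomers. This gives up regiocontrol but removes steps 8 to 11. It makes no compound outside the list (entry F0).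

## Further compounds

F1 | step 7 | 1-[4-methoxy-2,6-bis(methoxymethoxy)phenyl]ethanone | CC(=O)c1c(OCOC)cc(OC)cc1OCOC
F2 | step 7 | 4-(methoxymethoxy)benzaldehyde | COCOc1ccc(C=O)cc1
F3 | step 7 | (E)-1-[4-methoxy-2,6-bis(methoxymethoxy)phenyl]-3-[4-(methoxymethoxy)phenyl]prop-2-en-1-one | COCOc1ccc(/C=C/C(=O)c2c(OCOC)cc(OC)cc2OCOC)cc1
F4 | step 7 | [4-methoxy-2,6-bis(methoxymethoxy)phenyl]{(2R,3S)-3-[4-(methoxymethoxy)phenyl]oxiran-2-yl}methanone | O=C(c1c(OCOC)cc(OC)cc1OCOC)[C@@H]1O[C@H]1c1ccc(OCOC)cc1
F5 | step 5 | (R)-2-(methoxymethoxy)-3-[4-(methoxymethoxy)phenyl]propanal | COCO[C@H](Cc1ccc(OCOC)cc1)C=O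
F6 | step 5 | (2R)-1-[4-methoxy-2,6-bis(methoxymethoxy)phenyl]-2-(methoxymethoxy)-3-[4-(methoxymethoxy)phenyl]propan-1-ol (C1 epimers) | COCO[C@H](Cc1ccc(OCOC)cc1)C(O)c1c(OCOC)cc(OC)cc1OCOC
F7 | step 6 | (R)-5-(4-hydroxybenzyl)-2,2-dimethyl-1,3-dioxolan-4-one | CC1(C)O[C@H](Cc2ccc(O)cc2)C(=O)O1
F8 | step 6 | (R)-5-[4-(methoxymethoxy)benzyl]-2,2-dimethyl-1,3-dioxolan-4-one | CC1(C)O[C@H](Cc2ccc(OCOC)cc2)C(=O)O1
F9 | step 6 | (R)-2-hydroxy-1-[4-methoxy-2,6-bis(methoxymethoxy)phenyl]-3-[4-(methoxymethoxy)phenyl]propan-1-one | O[C@H](Cc1ccc(OCOC)cc1)C(=O)c1c(OCOC)cc(OC)cc1OCOC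
F0 | step 10 | none | none
A1 | alternative 1 | 1-[4-methoxy-2,6-bis(methoxymethoxy)-3-(3-methylbut-2-enyl)phenyl]ethanone | CC(=O)c1c(OCOC)cc(OC)c(CC=C(C)C)c1OCOC
A2 | alternative 1 | (E)-1-[4-methoxy-2,6-bis(methoxymethoxy)-3-(3-methylbut-2-enyl)phenyl]-3-[4-(methoxymethoxy)phenyl]prop-2-en-1-one | COCOc1ccc(/C=C/C(=O)c2c(OCOC)cc(OC)c(CC=C(C)C)c2OCOC)cc1
A3 | alternative 1 | [4-methoxy-2,6-bis(methoxymethoxy)-3-(3-methylbut-2-enyl)phenyl]{(2R,3S)-3-[4-(methoxymethoxy)phenyl]oxiran-2-yl}methanone | O=C(c1c(OCOC)cc(OC)c(CC=C(C)C)c1OCOC)[C@@H]1O[C@H]1c1ccc(OCOC)cc1
A4 | alternative 2 | 4-methoxy-6-(methoxymethoxy)-3-(3-methylbut-2-enyl)-2-{1-[4-(methoxymethoxy)phenyl]-2-oxoethoxy}benzaldehyde (racemic) | O=CC(Oc1c(CC=C(C)C)c(OC)cc(OCOC)c1C=O)c1ccc(OCOC)cc1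
A5 | alternative 3 | 5-hydroxy-7-methoxy-3-(methoxymethoxy)-8-(3-methylbut-2-enyl)chromen-4-one | COCOc1coc2c(CC=C(C)C)c(OC)cc(O)c2c1=O
A6 | alternative 3 | 4-hydroxyphenylboronic acid | OB(O)c1ccc(O)cc1
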